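The route rests on disconnecting the depside ester at the oxygen on ring B C3: the C(=O)–O–C3 unit is traced back to a C(=O)–C3 diaryl ketone. Ring B C3 lies between the C2 methoxy and the C4 oxygen and para to the C6 propyl group, so it is the aryl carbon best able to migrate to oxygen; ring A is switched off as its bis(benzyl carbonate). One Baeyer–Villiger oxidation therefore turns the hindered benzophenone into the aryl ester without acylating a crowded phenol. The precursor is the fully benzyl-protected ketone made by adding a ring A aryllithium to a ring B C3 aldehyde; one hydrogenolysis then releases the target.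

Key step: step 12

Remarks: Ring A is the 2,4-dioxygenated 6-propylbenzoyl ring (C1 carries the carbonyl). Ring B is the benzoate ring (C1 carboxyl, C2 methoxy, C3 ester oxygen, C4 oxygen, C6 propyl). The target has no stereocentre. Compounds 3, 4, 5, 14 and 18 are racemic (4 and 5 also cis/trans and keto–enol mixtures); their stereocentres vanish in the next transformation, so they are written without stereodescriptors.

Step 1
Reactants: 1 dibenzyl malonate; 2 (E)-hept-3-en-2-one
Product: 4 benzyl 2,4-dioxo-6-propylcyclohexane-1-carboxylate, via Michael adduct 3 (not isolated)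
Conditions: KOtBu (1.1 equiv), THF, 0 °C → 65 °C; then 1 M HCl
Reagents that add atoms: none
Why: Michael addition of the malonate anion to the enone followed by intramolecular Claisen (Dieckmann-type) condensation of the methyl ketone enolate onto one benzyl ester is the standard [3+3] entry to 5-alkylcyclohexane-1,3-dione carboxylates, and deprotonation of the acidic β-diketone product drives it forward.

Step 2
Reactants: 4 benzyl 2,4-dioxo-6-propylcyclohexane-1-carboxylate
Product: 6 benzyl 2,4-dihydroxy-6-propylbenzoate, via bromodione 5 (not isolated)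
Conditions: Br2 (1.0 equiv), DMF, 0 °C → rt, then 80 °C
Reagents that add atoms: none
Why: Electrophilic α-bromination at C3 between the two carbonyl groups followed by thermal dehydrobromination and enolisation is the classical oxidative aromatisation of such diones to resorcylate esters, with DMF tempering the HBr so that the benzyl ester should survive.

Step 3
Reactants: 6 benzyl 2,4-dihydroxy-6-propylbenzoate
Product: 7 benzyl 4-(benzyloxy)-2-hydroxy-6-propylbenzoate
Conditions: BnBr (1.05 equiv), K2CO3, acetone, 56 °C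
Reagents that add atoms: benzyl bromide, BrCc1ccccc1
Why: Williamson etherification should be selective for the unhindered and more acidic C4 hydroxyl, because the C2 hydroxyl is held in a hydrogen bond to the ester carbonyl.

Step 4
Reactants: 7 benzyl 4-(benzyloxy)-2-hydroxy-6-propylbenzoate
Product: 8 benzyl 4-(benzyloxy)-3-formyl-2-hydroxy-6-propylbenzoate
Conditions: MgCl2 (anhydrous), Et3N, (CH2O)n, MeCN, 80 °C; then 1 M HCl
Reagents that add atoms: paraformaldehyde (formaldehyde), C=O
Why: In the Casnati–Skattebøl ortho-formylation the magnesium phenoxide delivers formaldehyde only ortho to the free hydroxyl and a second formaldehyde accepts hydride to give the aldehyde; since C1 is substituted, C3, which is also activated by the C4 ether and the C6 propyl group, is the only site available.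

Step 5
Reactants: 8 benzyl 4-(benzyloxy)-3-formyl-2-hydroxy-6-propylbenzoate
Product: 9 benzyl 4-(benzyloxy)-3-formyl-2-methoxy-6-propylbenzoate
Conditions: MeI, K2CO3, DMF, 40 °C
Reagents that add atoms: iodomethane, CI
Why: Williamson O-methylation of the only acidic site, with the polar aprotic solvent breaking the chelate of the C2 hydroxyl to its carbonyl neighbours.

Step 6
Reactants: 10 5-propylbenzene-1,3-diol
Product: 11 1,3-bis(methoxymethoxy)-5-propylbenzene
Conditions: MOMCl, i-Pr2NEt, CH2Cl2, 0 °C → rt
Reagents that add atoms: chloromethyl methyl ether, COCCl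
Why: O-Alkylation of both phenols with chloromethyl methyl ether gives acetal ethers that are inert to organolithium reagents and can later be removed with dilute acid.

Step 7
Reactants: 11 1,3-bis(methoxymethoxy)-5-propylbenzene
Product: 12 2-bromo-1,5-bis(methoxymethoxy)-3-propylbenzene
Conditions: NBS (1.0 equiv), MeCN, 0 °C → rt
Reagents that add atoms: N-bromosuccinimide, O=C1CCC(=O)N1Br
Why: Electrophilic aromatic bromination of a 3,5-dialkoxyalkylbenzene should go to the carbon next to the propyl group (ortho to one ether oxygen, para to the other) rather than to the crowded carbon between the two oxygens, and one equivalent at low temperature limits dibromination.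

Step 8
Reactants: 12 2-bromo-1,5-bis(methoxymethoxy)-3-propylbenzene; 9 benzyl 4-(benzyloxy)-3-formyl-2-methoxy-6-propylbenzoate
Product: 14 benzyl 4-(benzyloxy)-3-{[2,4-bis(methoxymethoxy)-6-propylphenyl](hydroxy)methyl}-2-methoxy-6-propylbenzoate (racemate), via aryllithium 13 (not isolated)
Conditions: n-BuLi (1.05 equiv), THF, −78 °C; then 9, −78 → −40 °C; aq. NH4Cl
Reagents that add atoms: none
Why: Bromine–lithium exchange followed by 1,2-addition of the aryllithium to the aldehyde should outpace attack on the benzyl ester, which is shielded by two ortho substituents, and the racemic carbinol centre is erased in step 9.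

Step 9
Reactants: 14 benzyl 4-(benzyloxy)-3-{[2,4-bis(methoxymethoxy)-6-propylphenyl](hydroxy)methyl}-2-methoxy-6-propylbenzoate
Product: 15 benzyl 4-(benzyloxy)-3-[2,4-bis(methoxymethoxy)-6-propylbenzoyl]-2-methoxy-6-propylbenzoate
Conditions: Dess–Martin periodinane, CH2Cl2, rt
Reagents that add atoms: none
Why: Dess–Martin oxidation converts the secondary, doubly benzylic alcohol into the ketone under nearly neutral conditions that leave the acetals, the benzyl groups and the ester untouched.

Step 10
Reactants: 15 benzyl 4-(benzyloxy)-3-[2,4-bis(methoxymethoxy)-6-propylbenzoyl]-2-methoxy-6-propylbenzoate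
Product: 16 benzyl 4-(benzyloxy)-3-(2,4-dihydroxy-6-propylbenzoyl)-2-methoxy-6-propylbenzoate
Conditions: conc. HCl (cat.), MeOH/THF, 40 °C
Reagents that add atoms: none
Why: Acid-catalysed transacetalisation to methanol removes both methoxymethyl groups, while the aryl benzyl ether, the aryl methyl ether and the doubly ortho-substituted benzyl ester are stable to dilute acid at this temperature.

Step 11
Reactants: 16 benzyl 4-(benzyloxy)-3-(2,4-dihydroxy-6-propylbenzoyl)-2-methoxy-6-propylbenzoate
Product: 17 benzyl 4-(benzyloxy)-3-(2,4-bis{[(benzyloxy)carbonyl]oxy}-6-propylbenzoyl)-2-methoxy-6-propylbenzoate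
Conditions: CbzCl (3 equiv), Et3N, DMAP (cat.), CH2Cl2, 0 °C → rt
Reagents that add atoms: benzyl chloroformate, O=C(Cl)OCc1ccccc1
Why: DMAP-catalysed O-acylation with the chloroformate converts both ring A phenols into benzyl carbonates, the excess reagent being there for the slower, hydrogen-bonded ortho hydroxyl.

Step 12
Reactants: 17 benzyl 4-(benzyloxy)-3-(2,4-bis{[(benzyloxy)carbonyl]oxy}-6-propylbenzoyl)-2-methoxy-6-propylbenzoate
Product: 19 benzyl 4-(benzyloxy)-3-[(2,4-bis{[(benzyloxy)carbonyl]oxy}-6-propylbenzoyl)oxy]-2-methoxy-6-propylbenzoate, via Criegee adduct 18 (not isolated)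
Conditions: CF3CO3H [from (CF3CO)2O and urea·H2O2], Na2HPO4, CH2Cl2, 0 °C → rt
Reagents that add atoms: trifluoroperacetic acid, OOC(=O)C(F)(F)F
Why: Trifluoroperacetic acid, generated from trifluoroacetic anhydride and urea–hydrogen peroxide, attacks the ketone carbonyl to give the tetrahedral peroxy hemiketal 18; ring B C3 then moves from the carbinol carbon to the adjacent peroxide oxygen while trifluoroacetate departs, so the carbonyl C–O bond and the O–C3 bond arise in a single event. The closest known reaction type is the Baeyer–Villiger oxidation of unsymmetrical benzophenones to aryl benzoates, in which the more electron-rich aryl group migrates. No ring is closed and no stereocentre is formed. The selectivity required is migration of ring B and not of ring A: ring B C3 has ether oxygens on both ortho carbons (C2 methoxy, C4 benzyloxy) and a para propyl group to stabilise the developing positive charge, whereas the ortho and para oxygens of ring A are carbonate oxygens whose lone pairs are drawn into the carbonate carbonyls. Because four ortho substituents flank the carbonyl, a small and strongly electrophilic peracid is chosen, and the phosphate buffer keeps trifluoroacetic acid from cleaving the new aryl ester or the carbonates.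

Step 13
Reactants: 19 benzyl 4-(benzyloxy)-3-[(2,4-bis{[(benzyloxy)carbonyl]oxy}-6-propylbenzoyl)oxy]-2-methoxy-6-propylbenzoate
Product: 20 3-[(2,4-dihydroxy-6-propylbenzoyl)oxy]-4-hydroxy-2-methoxy-6-propylbenzoic acid
Conditions: H2 (1 atm), 10% Pd/C, EtOAc, rt
Reagents that add atoms: none
Why: Catalytic hydrogenolysis cleaves all four benzylic C–O bonds (ether, ester and two carbonates), the carbonic acid half-esters lose CO2 spontaneously, and the aryl ester, which has no benzylic C–O bond, should be untouched under these neutral conditions.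

Compound list
1 | dibenzyl malonate | O=C(CC(=O)OCc1ccccc1)OCc1ccccc1 | starting material
2 | (E)-hept-3-en-2-one | CCC/C=C/C(C)=O | starting material
3 | dibenzyl 2-(2-oxoheptan-4-yl)propanedioate (racemate) | CCCC(CC(C)=O)C(C(=O)OCc1ccccc1)C(=O)OCc1ccccc1 | intermediate
4 | benzyl 2,4-dioxo-6-propylcyclohexane-1-carboxylate (racemic stereoisomer and tautomer mixture, drawn as the diketone) | CCCC1CC(=O)CC(=O)C1C(=O)OCc1ccccc1 | intermediate
5 | benzyl 3-bromo-2,4-dioxo-6-propylcyclohexane-1-carboxylate (stereoisomer mixture) | CCCC1CC(=O)C(Br)C(=O)C1C(=O)OCc1ccccc1 | intermediate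
6 | benzyl 2,4-dihydroxy-6-propylbenzoate | CCCc1cc(O)cc(O)c1C(=O)OCc1ccccc1 | intermediate
7 | benzyl 4-(benzyloxy)-2-hydroxy-6-propylbenzoate | CCCc1cc(OCc2ccccc2)cc(O)c1C(=O)OCc1ccccc1 | intermediate
8 | benzyl 4-(benzyloxy)-3-formyl-2-hydroxy-6-propylbenzoate | CCCc1cc(OCc2ccccc2)c(C=O)c(O)c1C(=O)OCc1ccccc1 | intermediate
9 | benzyl 4-(benzyloxy)-3-formyl-2-methoxy-6-propylbenzoate | CCCc1cc(OCc2ccccc2)c(C=O)c(OC)c1C(=O)OCc1ccccc1 | intermediate
10 | 5-propylbenzene-1,3-diol | CCCc1cc(O)cc(O)c1 | starting material
11 | 1,3-bis(methoxymethoxy)-5-propylbenzene | CCCc1cc(OCOC)cc(OCOC)c1 | intermediate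
12 | 2-bromo-1,5-bis(methoxymethoxy)-3-propylbenzene | CCCc1cc(OCOC)cc(OCOC)c1Br | intermediate
13 | [2,4-bis(methoxymethoxy)-6-propylphenyl]lithium | [Li]c1c(CCC)cc(OCOC)cc1OCOC | intermediate
14 | benzyl 4-(benzyloxy)-3-{[2,4-bis(methoxymethoxy)-6-propylphenyl](hydroxy)methyl}-2-methoxy-6-propylbenzoate (racemate) | CCCc1cc(OCOC)cc(OCOC)c1C(O)c1c(OCc2ccccc2)cc(CCC)c(C(=O)OCc2ccccc2)c1OC | intermediate
15 | benzyl 4-(benzyloxy)-3-[2,4-bis(methoxymethoxy)-6-propylbenzoyl]-2-methoxy-6-propylbenzoate | CCCc1cc(OCOC)cc(OCOC)c1C(=O)c1c(OCc2ccccc2)cc(CCC)c(C(=O)OCc2ccccc2)c1OC | intermediate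
16 | benzyl 4-(benzyloxy)-3-(2,4-dihydroxy-6-propylbenzoyl)-2-methoxy-6-propylbenzoate | CCCc1cc(O)cc(O)c1C(=O)c1c(OCc2ccccc2)cc(CCC)c(C(=O)OCc2ccccc2)c1OC | intermediate
17 | benzyl 4-(benzyloxy)-3-(2,4-bis{[(benzyloxy)carbonyl]oxy}-6-propylbenzoyl)-2-methoxy-6-propylbenzoate | CCCc1cc(OC(=O)OCc2ccccc2)cc(OC(=O)OCc2ccccc2)c1C(=O)c1c(OCc2ccccc2)cc(CCC)c(C(=O)OCc2ccccc2)c1OC | intermediate
18 | benzyl 4-(benzyloxy)-3-[(2,4-bis{[(benzyloxy)carbonyl]oxy}-6-propylphenyl)(hydroxy)(trifluoroacetylperoxy)methyl]-2-methoxy-6-propylbenzoate (racemate) | CCCc1cc(OC(=O)OCc2ccccc2)cc(OC(=O)OCc2ccccc2)c1C(O)(OOC(=O)C(F)(F)F)c1c(OCc2ccccc2)cc(CCC)c(C(=O)OCc2ccccc2)c1OC | intermediate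
19 | benzyl 4-(benzyloxy)-3-[(2,4-bis{[(benzyloxy)carbonyl]oxy}-6-propylbenzoyl)oxy]-2-methoxy-6-propylbenzoate | CCCc1cc(OC(=O)OCc2ccccc2)cc(OC(=O)OCc2ccccc2)c1C(=O)Oc1c(OCc2ccccc2)cc(CCC)c(C(=O)OCc2ccccc2)c1OC | intermediate
20 | 3-[(2,4-dihydroxy-6-propylbenzoyl)oxy]-4-hydroxy-2-methoxy-6-propylbenzoic acid | CCCc1cc(O)cc(O)c1C(=O)Oc1c(O)cc(CCC)c(C(=O)O)c1OC | target

Total step count: 13
Longest linear sequence: 11 steps (steps 1–5, then 8–13); the ring A branch (steps 6–7) joins at step 8.

Steps most likely to fail

Step 12. The peracid may add too slowly to a carbonyl carbon flanked by four ortho substituents. Electrophilic hydroxylation of ring B at C5, over-oxidation of the product or partial migration of ring A could then compete with the desired oxygen insertion. The fallback makes the ester bond by acylation instead; it sets out from 9 and 7 and rejoins the route at 20. Dakin-type oxidation of aldehyde 9 with mCPBA in CH2Cl2 should give benzyl 4-(benzyloxy)-3-(formyloxy)-2-methoxy-6-propylbenzoate F1. Methanolysis of the formate with Et3N in MeOH at 0 °C should then give benzyl 4-(benzyloxy)-3-hydroxy-2-methoxy-6-propylbenzoate F2. In parallel, phenol 7 is benzylated (BnBr, K2CO3, DMF, 60 °C) to benzyl 2,4-bis(benzyloxy)-6-propylbenzoate F3, which is saponified (KOH, DMSO/H2O, 90 °C) to 2,4-bis(benzyloxy)-6-propylbenzoic acid F4. Acid F4 and phenol F2 are condensed through the mixed anhydride ((CF3CO)2O, toluene, rt) to benzyl 4-(benzyloxy)-3-{[2,4-bis(benzyloxy)-6-propylbenzoyl]oxy}-2-methoxy-6-propylbenzoate F5. Hydrogenolysis of F5 (H2, 10% Pd/C, EtOAc) should give 20.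

Step 4. Chelation of magnesium between the phenoxide and the neighbouring ester may make the formylation sluggish, leading to incomplete conversion or to O-methoxymethylation on prolonged heating. The fallback brings in the C3 carbon by sigmatropic rearrangement; it sets out from 7 and rejoins at 9. O-Allylation (allyl bromide, K2CO3, DMF, 50 °C) should give benzyl 4-(benzyloxy)-2-(prop-2-en-1-yloxy)-6-propylbenzoate F6. Aromatic Claisen rearrangement (N,N-diethylaniline, 190 °C) can only go to C3, the one free ortho carbon, and should give benzyl 4-(benzyloxy)-2-hydroxy-3-(prop-2-en-1-yl)-6-propylbenzoate F7. Methylation (MeI, K2CO3, DMF) gives benzyl 4-(benzyloxy)-2-methoxy-3-(prop-2-en-1-yl)-6-propylbenzoate F8. Double-bond migration (RuHCl(CO)(PPh3)3 cat., toluene, 80 °C) gives benzyl 4-(benzyloxy)-2-methoxy-3-[(E)-prop-1-en-1-yl]-6-propylbenzoate F9. Lemieux–Johnson cleavage (OsO4 cat., NaIO4, 2,6-lutidine, dioxane/H2O) should then give 9.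

Step 2. Bromide and HBr may cleave the benzyl ester at the temperature needed for dehydrobromination, after which the free acid decarboxylates; ring over-bromination is a second concern. The fallback carboxylates the arene instead of building the ring; it sets out from 10 and rejoins at 7, bypassing steps 1–3. Carboxylation of 10 with methyl magnesium carbonate (MeOMgOCO2Me, DMF, 120 °C; then cold dilute HCl) should give 2,4-dihydroxy-6-propylbenzoic acid F10. Benzylation of the carboxylate and the C4 hydroxyl (BnBr 2.1 equiv, K2CO3, DMF, rt) should then give 7.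

Further compounds
F1 | step 12 | benzyl 4-(benzyloxy)-3-(formyloxy)-2-methoxy-6-propylbenzoate | CCCc1cc(OCc2ccccc2)c(OC=O)c(OC)c1C(=O)OCc1ccccc1
F2 | step 12 | benzyl 4-(benzyloxy)-3-hydroxy-2-methoxy-6-propylbenzoate | CCCc1cc(OCc2ccccc2)c(O)c(OC)c1C(=O)OCc1ccccc1
F3 | step 12 | benzyl 2,4-bis(benzyloxy)-6-propylbenzoate | CCCc1cc(OCc2ccccc2)cc(OCc2ccccc2)c1C(=O)OCc1ccccc1
F4 | step 12 | 2,4-bis(benzyloxy)-6-propylbenzoic acid | CCCc1cc(OCc2ccccc2)cc(OCc2ccccc2)c1C(=O)O
F5 | step 12 | benzyl 4-(benzyloxy)-3-{[2,4-bis(benzyloxy)-6-propylbenzoyl]oxy}-2-methoxy-6-propylbenzoate | CCCc1cc(OCc2ccccc2)cc(OCc2ccccc2)c1C(=O)Oc1c(OCc2ccccc2)cc(CCC)c(C(=O)OCc2ccccc2)c1OC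
F6 | step 4 | benzyl 4-(benzyloxy)-2-(prop-2-en-1-yloxy)-6-propylbenzoate | CCCc1cc(OCc2ccccc2)cc(OCC=C)c1C(=O)OCc1ccccc1
F7 | step 4 | benzyl 4-(benzyloxy)-2-hydroxy-3-(prop-2-en-1-yl)-6-propylbenzoate | CCCc1cc(OCc2ccccc2)c(CC=C)c(O)c1C(=O)OCc1ccccc1
F8 | step 4 | benzyl 4-(benzyloxy)-2-methoxy-3-(prop-2-en-1-yl)-6-propylbenzoate | CCCc1cc(OCc2ccccc2)c(CC=C)c(OC)c1C(=O)OCc1ccccc1
F9 | step 4 | benzyl 4-(benzyloxy)-2-methoxy-3-[(E)-prop-1-en-1-yl]-6-propylbenzoate | CCCc1cc(OCc2ccccc2)c(/C=C/C)c(OC)c1C(=O)OCc1ccccc1
F10 | step 2 | 2,4-dihydroxy-6-propylbenzoic acid | CCCc1cc(O)cc(O)c1C(=O)O
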